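## Structural features

The target is a linear trimer of 2-(4-hydroxyphenyl)chroman (flavan) units, each with a 7,8-dihydroxylated ring A; C4 of the upper unit T is bonded to C6 of the middle unit M, and C4 of M to C6 of the terminal unit B (flavan numbering throughout). Its nine stereocentres form three contiguous C2/C3/C4 triads: T is 2R,3R,4S (2,3-cis, 3,4-trans), M is 2R,3S,4R (2,3-trans, 3,4-trans), and B is 2R,3R,4R, an all-cis 3,4-diol with both oxygens on the face of the C2 aryl group. Every C4 is benzylic to a ring A activated by O1 (ortho) and O7 (para), so the C4–OH of B ionises in acid and is open to hydrogenolysis, the two C4–C6 bonds can reopen under strong acid, and each C2–O1 bond is a benzylic ether that a para-oxygen on ring B helps to break. The six pyrogallol-type hydroxyls are oxidised readily in base and air, so the last operations must be neutral. The real difficulty is to join three nearly identical, weakly nucleophilic A rings at C6 with control of C4, and to place both oxygens of B syn to its aryl group. In T the C3 hydroxyl and the C4 aryl group are trans, and C4 is bonded to C4a, the ring A carbon para to O7 and ortho to O1; this is the pattern left when a C3–C4 epoxide is opened at C4, with inversion, by that arene carbon, and the key step uses it to close ring C of T.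

## Logic of the disconnections

**26 ⇒ 25.** The six benzyl–oxygen bonds on O7 and O8 of the three A rings are cut last. Hydrogenolysis is the only neutral way to free pyrogallol-type phenols, and it leaves the two interflavan bonds alone. The demand is that the benzylic C4–OH of unit B is not reduced, so the catalyst is Pd(OH)2 on carbon without acid and the reaction is stopped once the ethers are gone.

**25 ⇒ 24.** Seven acyl–oxygen bonds are cut together: three aryl pivalates, the acetate on O3 of M, and both C–O bonds of the cyclic carbonate on B. All are esters, so one methanolysis removes them while the oxidisable phenols are still benzylated, and no acid ever meets the C4–O bond of B. The demand is mild base and exclusion of air.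

**24 ⇒ 23.** The C4(T)–C4a(T) bond is cut and the C3 oxygen is folded back onto C4 as a trans epoxide. The cut is placed there because the 3,4-trans relation and the para oxygen at C7 are what an anti epoxide opening by that arene carbon leaves. The gain is that ring C of T and C4 come from an open-chain aryl ether whose stereocentres are each set by a reagent. The forward step must be an anti, 6-endo opening that ionises no other benzylic C–O bond. Compared with an all-benzyl, acetonide-protected version of the same skeleton, 23 therefore differs in three spectator groups: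
- a pivalate, not an ether, para to C2 on each ring B, so that no C2–O bond is activated;
- a cyclic carbonate, not a ketal, on the diol of B, because it is a weaker Lewis base, is tethered, and needs no acid for removal;
- an acetate on O3 of M, put on and taken off without strong base or acid.

**23 ⇒ 22 + 10.** The C2(T)–O1(T) ether bond is cut. Mitsunobu inversion of an erythro epoxy alcohol gives the threo ether that becomes the 2,3-cis ring. The demand is clean SN2 at a benzylic carbinol, which the electron-poor aryl group and the adjacent epoxide favour.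

**22 ⇒ 21.** The two C–O bonds of the epoxide are cut. The alkene is an electron-rich styrene whose epoxide is acid-labile, so oxygen is transferred by a chiral dioxirane in carbonate buffer, not by a titanium tartrate. The catalyst must override the weak preference of the allylic hydroxyl for the other face.

**21 ⇒ 20 + 6.** The bond between C6(M) and the carbon that becomes C4(T) is cut while that carbon is still sp2. A Suzuki–Miyaura coupling makes this interflavan bond at an unambiguous position and brings in C2, C3, C4 and ring B of T as one enantiopure three-carbon unit. This replaces a formylation, aldol and ketone-reduction sequence. The base must be mild enough for the carbonate and the esters.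

**20 ⇒ 19 ⇒ 18.** The O-acetyl bond and the C6(M)–Br bond are cut. The acetate blocks the only other secondary alcohol before the second Mitsunobu reaction. The bromine goes to the one position of the new ring A that is para to O1 and ortho to O7, so its position is not in doubt.

**18 ⇒ 17 ⇒ 16 + 10 ⇒ 15 ⇒ 14 + 6.** The same four cuts are repeated for unit M: C4–C4a, C2–O1, the epoxide oxygen, and the aryl–alkenyl bond. The only change is the epoxide face. The natural Shi ketone gives the threo epoxy alcohol, so Mitsunobu inversion and anti opening now give the 2,3-trans-3,4-trans ring. Both rings thus come from 6 and 10.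

**14 ⇒ 12 (through 13).** The C3–O and C4–O bonds of the carbonate and the C6–Br bond are cut back to a 2H-chromene. A bromonium ion forms anti to the C2 aryl group, water opens it at C4, and a CO2-derived carbonate displaces bromide at C3. Both oxygens therefore arrive on the aryl face, which osmium tetroxide would not reach. The demand is facial selectivity in the first event and SN2 closure in the second.

**12 ⇒ 11 ⇒ 4 + 10.** C4–C4a is cut (gold-catalysed hydroarylation of an aryl propargyl ether) and then C2–O1 (Mitsunobu inversion of a propargylic alcohol). Unit B is thus made through the same two ring bonds as T and M. The demand is that the hydroarylation does not ionise the propargylic C–O bond.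

**6 ⇒ 4 (through 5); 4 ⇒ 3 ⇒ 2 ⇒ 1.** The C–B bond, the C–Si bond, the carbinol–alkyne C–C bond and the pivaloyl–oxygen bond are cut. One catalytic asymmetric alkynylation of an aromatic aldehyde sets the stereocentre that becomes C2 of all three units.

**10 ⇒ 8 (through 9) ⇒ 7.** The aryl C–O bond is traced to a formyl group (Baeyer–Villiger/Dakin sequence) and the benzyl ethers to a commercial catechol aldehyde. This fixes which oxygen of the pyrogallol pattern is free, which direct benzylation of the triol would not.

## Other disconnections considered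

**Alternative 1:** The cut removes ring A of M at C8a–C8, C7–C6 and C8a–C4a. In the forward step the diazo enone A2, attached through its diazo carbon to C4 of a finished unit T, would be photolysed. Wolff rearrangement would give a vinylketene that adds di-tert-butoxyethyne A3 in a [2+2] step; the cyclobutenone would open (4π) and reclose (6π) to the phenol A1.
- In its favour: C4 of T ends on C6 of M by construction, which equals the cross-coupling of the chosen plan and is better than any Friedel–Crafts union. The conditions are neutral, and no cation is formed next to acid-labile groups; on that point the pericyclic cascade is the better of the two.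
- Against it: A1 stops at a phenol whose C4a is unsubstituted. Ring C of M, its three stereocentres and the whole M–B bond still have to be made, so the hard part is postponed. The two tert-butyl ethers must later be exchanged under acid. A3 is not commercial and is thermally fragile. The C4–H next to the carbene carbon invites a 1,2-hydride shift that would erase C4 of T.
- Comparison: it builds an aromatic ring that the chosen plan buys in oxidised form. It is cleaner in mechanism and much poorer in step economy.

**Alternative 2:** The cut is C3(B)–C4(B). In the forward step SmI2 would reduce the aryl aldehyde of the dialdehyde A5 to a ketyl that adds to the α-aryloxy aldehyde, closing ring C of B as the diol A4.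
- In its favour: the acid-labile benzylic diol is made last and needs no protecting group, so no C4–O bond of B has to survive the two Lewis-acid ring closures; on this point it is better than the chosen plan. Samarium-bridged pinacol cyclisations give cis diols, and the conditions spare benzyl ethers.
- Against it: C2 of B in A5 is both benzylic and α to a formyl group, so it can epimerise. A ketyl next to an aryloxy group can expel it (reductive C–O cleavage by divalent samarium). A cis diol would be expected to form anti to the neighbouring aryl group, which gives 2,3-trans and not the all-cis triad. Two aldehydes would have to be carried or unmasked on a trimer.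
- Comparison: the ring closures are equal in count (one per ring). The chosen plan sets the B triad by two stereospecific anti events on a monomer, while the alternative relies on diastereoselection at the last carbon–carbon bond of the synthesis.

**Alternative 3:** The cuts are O1(M)–C2(M) and C3(M)–C4(M). In the forward step a chiral phosphoric acid would dehydrate the diaryl carbinol A7 to an o-quinone methide, which adds the (E)-styrylboronate A8 to give A6; oxidation of the C–B bond would give the C3 hydroxyl with retention.
- In its favour: the whole pyran ring of M and three stereocentres come in one convergent step, the alkene geometry encodes 2,3-trans, and the boronate is a clean hydroxyl surrogate. For unit M alone this is the more step-economic disconnection.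
- Against it: the quinone methide is made by acid ionisation at the future C4 of M, next to a unit B whose own benzylic C4–O bond (a ketal in A7) is at least as easy to ionise. The catalyst must override two existing chiral units. An alkenylboronate is a weak partner for an inverse-demand cycloaddition. Endo/exo control decides 3,4-trans against cis. A7 already contains the T–M bond, so that bond needs a separate solution.
- Comparison: the chosen plan uses the same ionic type of bond formation but ties each new stereocentre to a stereospecific substitution, not to catalyst–substrate matching.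

Key step: step 19

Assumption 1: the (R,R)-antipode of the ProPhenol ligand is taken to give the carbinol configuration of 3; if the first batch shows the opposite sense, the (S,S)-ligand is used and nothing else changes.

Assumption 2: the enantiomer of the fructose-derived Shi ketone (made from L-fructose) is treated as an available reagent.

## Route

Step 1
Reactants: 1 4-hydroxybenzaldehyde
Product: 2 4-formylphenyl pivalate
Conditions: t-BuCOCl, Et3N, DMAP (cat.), CH2Cl2, 0 °C to rt
Reagents that add atoms: pivaloyl chloride CC(C)(C)C(Cl)=O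
Why: Acylation of a phenol; the ester turns the future C2 aryl group from a donor into a weak acceptor, which later protects the benzylic C2–O bonds under Mitsunobu and Lewis-acid conditions, and it is removed in the same methanolysis as the other esters.

Step 2
Reactants: 2 4-formylphenyl pivalate
Product: 3 (S)-1-[4-(pivaloyloxy)phenyl]-3-(trimethylsilyl)prop-2-yn-1-ol
Conditions: Me3SiC≡CH (3 equiv), Me2Zn (3 equiv), (R,R)-ProPhenol (10 mol %), Ph3PO (20 mol %), toluene, 0 °C
Reagents that add atoms: trimethylsilylacetylene C#C[Si](C)(C)C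
Why: Catalytic enantioselective alkynylation of an aromatic aldehyde; the alkynylzinc is delivered to one aldehyde face inside the dinuclear zinc–ProPhenol complex, setting the stereocentre that becomes C2 of all three units. Aryl esters do not react with alkylzinc or alkynylzinc reagents at this temperature.

Step 3
Reactants: 3 (S)-1-[4-(pivaloyloxy)phenyl]-3-(trimethylsilyl)prop-2-yn-1-ol
Product: 4 (R)-1-[4-(pivaloyloxy)phenyl]prop-2-yn-1-ol
Conditions: Bu4NF, AcOH (1:1), THF, 0 °C
Reagents that add atoms: none
Why: Fluoride-induced protodesilylation of an alkynylsilane; buffering with acetic acid prevents acyl transfer from the aryl pivalate. The stereocentre is untouched; the descriptor changes only because silicon no longer raises the priority of the alkynyl group.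

Step 4
Reactants: 4 (R)-1-[4-(pivaloyloxy)phenyl]prop-2-yn-1-ol
Product: 6 (R,E)-1-[4-(pivaloyloxy)phenyl]-3-(4,4,5,5-tetramethyl-1,3,2-dioxaborolan-2-yl)prop-2-en-1-ol, via O-pinacolboryl ether 5 (not isolated)
Conditions: pinacolborane (2.5 equiv), Cp2Zr(H)Cl (10 mol %), Et3N (10 mol %), CH2Cl2, rt to 40 °C; aq. NH4Cl work-up
Reagents that add atoms: pinacolborane [H]B1OC(C)(C)C(C)(C)O1
Why: Zirconium-catalysed hydroboration of a terminal alkyne is syn and puts boron on the terminal carbon, so the (E)-alkenylboronate should result; the hydroxyl is capped in the flask as a borate and freed on work-up. The ester tolerates the borane.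

Step 5
Reactants: 7 2,3-dihydroxybenzaldehyde
Product: 8 2,3-bis(benzyloxy)benzaldehyde
Conditions: BnBr (2.2 equiv), K2CO3, DMF, 60 °C
Reagents that add atoms: benzyl bromide BrCc1ccccc1
Why: Williamson etherification of both phenols; the aldehyde marks the carbon that will carry the free hydroxyl.

Step 6
Reactants: 8 2,3-bis(benzyloxy)benzaldehyde
Product: 10 2,3-bis(benzyloxy)phenol, via aryl formate 9 (not isolated)
Conditions: m-CPBA, CH2Cl2, rt; then K2CO3, MeOH, 0 °C
Reagents that add atoms: 3-chloroperoxybenzoic acid OOC(=O)c1cccc(Cl)c1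
Why: Baeyer–Villiger (Dakin-type) oxidation of an electron-rich aryl aldehyde; the aryl group migrates to give the formate, which is methanolysed to the phenol. The position of the free hydroxyl is fixed by the position of the formyl group.

Step 7
Reactants: 4 (R)-1-[4-(pivaloyloxy)phenyl]prop-2-yn-1-ol; 10 2,3-bis(benzyloxy)phenol
Product: 11 4-{(1S)-1-[2,3-bis(benzyloxy)phenoxy]prop-2-yn-1-yl}phenyl pivalate
Conditions: PPh3, iPrO2CN=NCO2iPr (DIAD), toluene, 0 °C to rt
Reagents that add atoms: none
Why: Mitsunobu etherification; the phenoxide displaces the oxyphosphonium group by SN2 with inversion, turning the (R)-carbinol into the (S)-ether. Ionisation is disfavoured by the alkynyl group and the acyloxy-substituted aryl ring.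

Step 8
Reactants: 11 4-{(1S)-1-[2,3-bis(benzyloxy)phenoxy]prop-2-yn-1-yl}phenyl pivalate
Product: 12 (2S)-7,8-bis(benzyloxy)-2-[4-(pivaloyloxy)phenyl]-2H-chromene
Conditions: Ph3PAuNTf2 (3 mol %), CH2Cl2, rt, dark
Reagents that add atoms: none
Why: Monovalent-gold-catalysed 6-endo-dig intramolecular hydroarylation of an aryl propargyl ether; the only free ortho carbon, para to a benzyloxy group, attacks the activated alkyne and forms C4–C4a. C2 takes no part and keeps its configuration; light is excluded because 2H-chromenes can ring-open photochemically.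

Step 9
Reactants: 12 (2S)-7,8-bis(benzyloxy)-2-[4-(pivaloyloxy)phenyl]-2H-chromene
Product: 14 all-cis 7,8-bis(benzyloxy)-6-bromo-2-[4-(pivaloyloxy)phenyl]chromane-3,4-diyl carbonate (unit B; absolute configuration as in the 2R,3R,4R diol of the target), via trans-bromohydrin 13 (not isolated)
Conditions: NBS (2.1 equiv), THF–H2O (4:1), 0 °C; solvent exchange; DBU (3 equiv), CO2 (1 atm), DMF, rt to 40 °C
Reagents that add atoms: N-bromosuccinimide O=C1CCC(=O)N1Br; water O; carbon dioxide O=C=O
Why: Bromonium formation on the electron-rich C3=C4 bond should occur on the face away from the C2 aryl group and water opens it at benzylic C4 (halohydrin formation), placing O4 on the aryl face; the second equivalent brominates C6, the only position para to O1. Carboxylation of the C4 alkoxide and 5-exo SN2 displacement of the C3 bromide with inversion (carboxylative cyclisation of a halohydrin) puts O3 on the same face. Two stereospecific anti events thus fix the all-cis triad.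

Step 10
Reactants: 14 unit B bromide; 6 (R,E)-alkenylboronate
Product: 15 allylic alcohol B (14 with Br replaced by the (1E,3R)-3-hydroxy-3-[4-(pivaloyloxy)phenyl]prop-1-en-1-yl group)
Conditions: Pd(OAc)2 (3 mol %), SPhos (6 mol %), K3PO4 (0.5 M aq., 2 equiv), THF, 35 °C
Reagents that add atoms: none
Why: Suzuki–Miyaura coupling with retention of alkene geometry; it forms the bond between C6 of B and the future C4 of M at the sp2 level, where regiochemistry is fixed by the bromide. The dilute phosphate base and low temperature are chosen to spare the carbonate and the aryl esters.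

Step 11
Reactants: 15 allylic alcohol B
Product: 16 threo epoxy alcohol B (C6 of unit B bonded to C2 of a (2R,3R)-oxirane whose C3 carries the (S)-hydroxy[4-(pivaloyloxy)phenyl]methyl group)
Conditions: D-fructose-derived Shi ketone (30 mol %), KHSO5 (as 2KHSO5·KHSO4·K2SO4), K2CO3, Bu4NHSO4, Na2B4O7/Na2EDTA buffer (pH 10.5), MeCN–CH2(OMe)2–H2O, 0 °C
Reagents that add atoms: potassium peroxymonosulfate [K+].[O-]S(=O)(=O)OO
Why: Shi epoxidation; the chiral dioxirane transfers oxygen to the trans-disubstituted aryl alkene through a spiro transition state and should give the (R,R)-type epoxide, which is threo to the carbinol and is also the face favoured by hydrogen bonding to the allylic hydroxyl. The carbonate buffer preserves the acid-labile electron-rich aryl epoxide, which a titanium alkoxide would open.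

Step 12
Reactants: 16 threo epoxy alcohol B; 10 2,3-bis(benzyloxy)phenol
Product: 17 2,3-bis(benzyloxy)phenyl ether of 16 with inverted (R)-configured ether carbon (erythro to the epoxide oxygen)
Conditions: PPh3, DIAD, toluene, 0 °C to rt
Reagents that add atoms: none
Why: Mitsunobu etherification with SN2 inversion at the benzylic carbinol; the acyloxy-substituted aryl ring and the adjacent epoxide both disfavour ionisation. Inversion of the threo alcohol gives the erythro ether needed for a 2,3-trans ring.

Step 13
Reactants: 17 aryl ether epoxide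
Product: 18 M–B dimer alcohol (2,3-trans-3,4-trans 7,8-bis(benzyloxy)-2-[4-(pivaloyloxy)phenyl]chroman-3-ol as unit M, C6 unsubstituted, bonded through C4 to C6 of the unit B carbonate)
Conditions: BF3·OEt2 (0.3 equiv), CH2Cl2 (0.005 M), −78 °C; Et3N quench
Reagents that add atoms: none
Why: Intramolecular Friedel–Crafts epoxy–arene cyclisation, the same reaction as the key step; the ortho carbon of the aryl ether attacks benzylic C4 anti to the epoxide oxygen in the 6-endo mode. Inversion of the trans epoxide gives the 3,4-trans relation and, with the erythro ether, the 2R,3S,4R-type triad of M.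

Step 14
Reactants: 18 M–B dimer alcohol
Product: 19 6-bromo M–B dimer alcohol (bromine on C6 of unit M)
Conditions: NBS (1.05 equiv), CH2Cl2, −40 to 0 °C
Reagents that add atoms: N-bromosuccinimide O=C1CCC(=O)N1Br
Why: Electrophilic aromatic bromination; C6 of the new ring A is the only free position para to a ring oxygen and ortho to a benzyloxy group, the acyloxy-substituted rings are deactivated, and ring A of B has no such position left.

Step 15
Reactants: 19 6-bromo M–B dimer alcohol
Product: 20 6-bromo M–B dimer 3-acetate
Conditions: Ac2O, pyridine, DMAP (cat.), CH2Cl2, rt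
Reagents that add atoms: acetic anhydride CC(=O)OC(C)=O
Why: Acylation of the secondary alcohol so that it cannot compete in the second Mitsunobu reaction; the acetate goes on without strong base or acid and comes off in step 20.

Step 16
Reactants: 20 6-bromo M–B dimer 3-acetate; 6 (R,E)-alkenylboronate
Product: 21 allylic alcohol MB (20 with Br replaced by the (1E,3R)-3-hydroxy-3-[4-(pivaloyloxy)phenyl]prop-1-en-1-yl group)
Conditions: Pd(OAc)2 (3 mol %), SPhos (6 mol %), K3PO4 (0.5 M aq., 2 equiv), THF, 35 °C
Reagents that add atoms: none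
Why: Suzuki–Miyaura coupling as in step 10; it makes the T–M interflavan bond at C6 of M before C4 of T is a stereocentre.

Step 17
Reactants: 21 allylic alcohol MB
Product: 22 erythro epoxy alcohol MB (C6 of unit M bonded to C2 of a (2S,3S)-oxirane whose C3 carries the (S)-hydroxy[4-(pivaloyloxy)phenyl]methyl group)
Conditions: L-fructose-derived Shi ketone (30 mol %), KHSO5 (as 2KHSO5·KHSO4·K2SO4), K2CO3, Bu4NHSO4, Na2B4O7/Na2EDTA buffer (pH 10.5), MeCN–CH2(OMe)2–H2O, 0 °C
Reagents that add atoms: potassium peroxymonosulfate [K+].[O-]S(=O)(=O)OO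
Why: Shi epoxidation under catalyst control; the enantiomeric ketone should deliver oxygen to the opposite alkene face and give the (S,S)-type epoxide, erythro to the carbinol. The opposing hydrogen-bond preference of the allylic hydroxyl is weak for an E-alkene without 1,3-allylic strain, and the buffer again protects the labile epoxide.

Step 18
Reactants: 22 erythro epoxy alcohol MB; 10 2,3-bis(benzyloxy)phenol
Product: 23 2,3-bis(benzyloxy)phenyl ether of 22 with inverted (R)-configured ether carbon (threo to the epoxide oxygen; the key precursor)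
Conditions: PPh3, DIAD, toluene, 0 °C to rt
Reagents that add atoms: none
Why: Mitsunobu etherification with SN2 inversion; the erythro alcohol becomes the threo ether that closes to a 2,3-cis ring. The acetate on M and the carbonate on B offer no competing hydroxyl.

Step 19
Reactants: 23 key precursor
Product: 24 protected trimer (ring C of T closed, 2,3-cis-3,4-trans, free C3 hydroxyl on T; 3-acetate on M; 3,4-carbonate on B; three aryl pivalates; six benzyl ethers)
Conditions: BF3·OEt2 (0.3 equiv), CH2Cl2 (0.005 M), −78 °C; Et3N quench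
Reagents that add atoms: none
Why: BF3 binds the epoxide oxygen and the C4–O bond, benzylic to ring A of M and supported by its ortho and para oxygens, lengthens; the ortho carbon of the tethered 2,3-bis(benzyloxy)phenyl ether, para to a benzyloxy group, attacks C4 from the side opposite the oxygen and the arenium ion loses a proton. The closest known reaction is the acid-promoted epoxy–arene cyclisation of aryl ethers of 3-aryl-2,3-epoxy alcohols to trans-4-arylchroman-3-ols. Ring C of T closes in the 6-endo mode with both epoxide carbons in the ring; the 5-exo closure at C3 is disfavoured because C3 cannot carry positive charge. The one new stereocentre, C4, is set by inversion of the trans epoxide and so follows from the face chosen in step 17, while C2 and C3 pass through unchanged and keep their cis relation. The selectivity needed is among benzylic C–O bonds: release of ring strain lets the epoxide react at −78 °C with substoichiometric Lewis acid, where the C2–O1 ether (para-pivaloyloxy aryl), the weakly basic tethered carbonate on C4 of B and the finished C4–C6 bond of M should not ionise. High dilution suppresses intermolecular alkylation at the free position para to the ether oxygen. The amine quench before warming protects the new doubly benzylic bond.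

Step 20
Reactants: 24 protected trimer
Product: 25 hexa-O-benzyl trimer (O7 and O8 of all three units benzylated; every other hydroxyl free)
Conditions: K2CO3, MeOH–THF (degassed), 0 °C to rt, argon; aq. NH4Cl
Reagents that add atoms: none
Why: Base-catalysed transesterification removes the three aryl pivalates, the acetate and the cyclic carbonate in one operation. No acid touches the benzylic C4–O bond of B, and the pyrogallol-type oxygens are still benzylated, so the basic medium cannot oxidise them.

Step 21
Reactants: 25 hexa-O-benzyl trimer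
Product: 26 the target, CNP0140823.2
Conditions: H2 (1 atm), Pd(OH)2/C, THF–MeOH, rt, no acid; filtration under argon
Reagents that add atoms: none
Why: Hydrogenolysis of the six aryl benzyl ethers; under neutral conditions these should cleave much faster than the benzylic C4–OH of B or the diarylmethine C4–C6 bonds. No stereocentre is involved.

## Compound list

1 | 4-hydroxybenzaldehyde | O=Cc1ccc(O)cc1 | starting material
2 | 4-formylphenyl pivalate | CC(C)(C)C(=O)Oc1ccc(C=O)cc1 | intermediate
3 | (S)-1-[4-(pivaloyloxy)phenyl]-3-(trimethylsilyl)prop-2-yn-1-ol | CC(C)(C)C(=O)Oc1ccc(cc1)[C@H](O)C#C[Si](C)(C)C | intermediate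
4 | (R)-1-[4-(pivaloyloxy)phenyl]prop-2-yn-1-ol | CC(C)(C)C(=O)Oc1ccc(cc1)[C@H](O)C#C | intermediate
5 | O-pinacolboryl ether of 6 | CC(C)(C)C(=O)Oc1ccc(cc1)[C@H](OB1OC(C)(C)C(C)(C)O1)/C=C/B1OC(C)(C)C(C)(C)O1 | intermediate (not isolated)
6 | (R,E)-1-[4-(pivaloyloxy)phenyl]-3-(pinacolboryl)prop-2-en-1-ol | CC(C)(C)C(=O)Oc1ccc(cc1)[C@H](O)/C=C/B1OC(C)(C)C(C)(C)O1 | intermediate
7 | 2,3-dihydroxybenzaldehyde | O=Cc1cccc(O)c1O | starting material
8 | 2,3-bis(benzyloxy)benzaldehyde | O=Cc1cccc(OCc2ccccc2)c1OCc1ccccc1 | intermediate
9 | 2,3-bis(benzyloxy)phenyl formate | O=COc1cccc(OCc2ccccc2)c1OCc1ccccc1 | intermediate (not isolated)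
10 | 2,3-bis(benzyloxy)phenol | Oc1cccc(OCc2ccccc2)c1OCc1ccccc1 | intermediate
11 | 4-{(1S)-1-[2,3-bis(benzyloxy)phenoxy]prop-2-yn-1-yl}phenyl pivalate | CC(C)(C)C(=O)Oc1ccc(cc1)[C@@H](Oc1cccc(OCc2ccccc2)c1OCc1ccccc1)C#C | intermediate
12 | (2S)-7,8-bis(benzyloxy)-2-[4-(pivaloyloxy)phenyl]-2H-chromene | CC(C)(C)C(=O)Oc1ccc(cc1)[C@H]1Oc2c(C=C1)ccc(OCc3ccccc3)c2OCc1ccccc1 | intermediate
13 | (2R,3S,4R)-7,8-bis(benzyloxy)-3,6-dibromo-2-[4-(pivaloyloxy)phenyl]chroman-4-ol (Br on C3 trans to the aryl group, OH on C4 cis to it) | Brc1cc2c(c(OCc3ccccc3)c1OCc1ccccc1)O[C@H](c1ccc(OC(=O)C(C)(C)C)cc1)[C@@H](Br)[C@@H]2O | intermediate (not isolated)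
14 | unit B bromide: all-cis 7,8-bis(benzyloxy)-6-bromo-2-[4-(pivaloyloxy)phenyl]chromane-3,4-diyl carbonate | Brc1cc2c(c(OCc3ccccc3)c1OCc1ccccc1)O[C@H](c1ccc(OC(=O)C(C)(C)C)cc1)[C@@H]1OC(=O)O[C@H]21 | intermediate
15 | allylic alcohol B: 14 with Br replaced by (1E,3R)-3-hydroxy-3-[4-(pivaloyloxy)phenyl]prop-1-en-1-yl | CC(C)(C)C(=O)Oc1ccc(cc1)[C@H](O)/C=C/c1cc2c(c(OCc3ccccc3)c1OCc1ccccc1)O[C@H](c1ccc(OC(=O)C(C)(C)C)cc1)[C@@H]1OC(=O)O[C@H]21 | intermediate
16 | threo epoxy alcohol B: (2R,3R)-oxirane on C6 of unit B, (S)-carbinol | CC(C)(C)C(=O)Oc1ccc(cc1)[C@H](O)[C@H]1O[C@@H]1c1cc2c(c(OCc3ccccc3)c1OCc1ccccc1)O[C@H](c1ccc(OC(=O)C(C)(C)C)cc1)[C@@H]1OC(=O)O[C@H]21 | intermediate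
17 | 2,3-bis(benzyloxy)phenyl ether of 16, ether carbon inverted (erythro) | CC(C)(C)C(=O)Oc1ccc(cc1)[C@@H](Oc1cccc(OCc2ccccc2)c1OCc1ccccc1)[C@H]1O[C@@H]1c1cc2c(c(OCc3ccccc3)c1OCc1ccccc1)O[C@H](c1ccc(OC(=O)C(C)(C)C)cc1)[C@@H]1OC(=O)O[C@H]21 | intermediate
18 | M–B dimer alcohol (unit M 2,3-trans-3,4-trans, free 3-OH, C6–H; unit B carbonate) | c1cc2c(c(OCc3ccccc3)c1OCc1ccccc1)O[C@H](c1ccc(OC(=O)C(C)(C)C)cc1)[C@@H](O)[C@@H]2c1cc2c(c(OCc3ccccc3)c1OCc1ccccc1)O[C@H](c1ccc(OC(=O)C(C)(C)C)cc1)[C@@H]1OC(=O)O[C@H]21 | intermediate
19 | 6-bromo M–B dimer alcohol | Brc1cc2c(c(OCc3ccccc3)c1OCc1ccccc1)O[C@H](c1ccc(OC(=O)C(C)(C)C)cc1)[C@@H](O)[C@@H]2c1cc2c(c(OCc3ccccc3)c1OCc1ccccc1)O[C@H](c1ccc(OC(=O)C(C)(C)C)cc1)[C@@H]1OC(=O)O[C@H]21 | intermediate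
20 | 6-bromo M–B dimer 3-acetate | Brc1cc2c(c(OCc3ccccc3)c1OCc1ccccc1)O[C@H](c1ccc(OC(=O)C(C)(C)C)cc1)[C@@H](OC(C)=O)[C@@H]2c1cc2c(c(OCc3ccccc3)c1OCc1ccccc1)O[C@H](c1ccc(OC(=O)C(C)(C)C)cc1)[C@@H]1OC(=O)O[C@H]21 | intermediate
21 | allylic alcohol MB: 20 with Br replaced by (1E,3R)-3-hydroxy-3-[4-(pivaloyloxy)phenyl]prop-1-en-1-yl | CC(C)(C)C(=O)Oc1ccc(cc1)[C@H](O)/C=C/c1cc2c(c(OCc3ccccc3)c1OCc1ccccc1)O[C@H](c1ccc(OC(=O)C(C)(C)C)cc1)[C@@H](OC(C)=O)[C@@H]2c1cc2c(c(OCc3ccccc3)c1OCc1ccccc1)O[C@H](c1ccc(OC(=O)C(C)(C)C)cc1)[C@@H]1OC(=O)O[C@H]21 | intermediate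
22 | erythro epoxy alcohol MB: (2S,3S)-oxirane on C6 of unit M, (S)-carbinol | CC(C)(C)C(=O)Oc1ccc(cc1)[C@H](O)[C@@H]1O[C@H]1c1cc2c(c(OCc3ccccc3)c1OCc1ccccc1)O[C@H](c1ccc(OC(=O)C(C)(C)C)cc1)[C@@H](OC(C)=O)[C@@H]2c1cc2c(c(OCc3ccccc3)c1OCc1ccccc1)O[C@H](c1ccc(OC(=O)C(C)(C)C)cc1)[C@@H]1OC(=O)O[C@H]21 | intermediate
23 | key precursor: 2,3-bis(benzyloxy)phenyl ether of 22, ether carbon inverted (threo) | CC(C)(C)C(=O)Oc1ccc(cc1)[C@@H](Oc1cccc(OCc2ccccc2)c1OCc1ccccc1)[C@@H]1O[C@H]1c1cc2c(c(OCc3ccccc3)c1OCc1ccccc1)O[C@H](c1ccc(OC(=O)C(C)(C)C)cc1)[C@@H](OC(C)=O)[C@@H]2c1cc2c(c(OCc3ccccc3)c1OCc1ccccc1)O[C@H](c1ccc(OC(=O)C(C)(C)C)cc1)[C@@H]1OC(=O)O[C@H]21 | intermediate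
24 | protected trimer, product of the key step (free 3-OH on T) | CC(C)(C)C(=O)Oc1ccc(cc1)[C@H]1Oc2c(ccc(OCc3ccccc3)c2OCc2ccccc2)[C@H](c2cc3c(c(OCc4ccccc4)c2OCc2ccccc2)O[C@H](c2ccc(OC(=O)C(C)(C)C)cc2)[C@@H](OC(C)=O)[C@@H]3c2cc3c(c(OCc4ccccc4)c2OCc2ccccc2)O[C@H](c2ccc(OC(=O)C(C)(C)C)cc2)[C@@H]2OC(=O)O[C@H]32)[C@H]1O | intermediate
25 | hexa-O-benzyl trimer | Oc1ccc(cc1)[C@H]1Oc2c(ccc(OCc3ccccc3)c2OCc2ccccc2)[C@H](c2cc3c(c(OCc4ccccc4)c2OCc2ccccc2)O[C@H](c2ccc(O)cc2)[C@@H](O)[C@@H]3c2cc3c(c(OCc4ccccc4)c2OCc2ccccc2)O[C@H](c2ccc(O)cc2)[C@H](O)[C@@H]3O)[C@H]1O | intermediate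
26 | CNP0140823.2 | Oc1ccc([C@H]2Oc3c(ccc(O)c3O)[C@H](c3cc4c(c(O)c3O)O[C@H](c3ccc(O)cc3)[C@@H](O)[C@@H]4c3cc4c(c(O)c3O)O[C@H](c3ccc(O)cc3)[C@H](O)[C@@H]4O)[C@H]2O)cc1 | target

## Step count and least certain steps

Total step count: 21. Longest linear sequence: 18 steps (steps 1–3 and 7–21, from 1 to 26).

**Step 19 (key step).** The most likely failure is that the C4 cation character outruns ring closure. A hydride could then shift from C3 to give a ketone (Meinwald-type rearrangement), the arene could capture C4 from the front side and erode the 3,4-trans relation, or another molecule could alkylate the free para position. The fallback sets out from 23 and returns at 25. Buffered acetolysis (AcOH, NaOAc, CH2Cl2, 0 °C) opens the epoxide at C4 to the hydroxy acetate F1, and Ac2O with pyridine gives the diacetate F2. Me3SiOTf (0.2 equiv, CH2Cl2, −60 °C) then ionises the benzylic acetate with participation of the C3 acetate. The trans-disubstituted acetoxonium ion has the same relative configuration as the trans epoxide, cannot undergo the hydride shift, and is opened at C4 by the arene with inversion (neighbouring-group-directed Friedel–Crafts alkylation), giving the 3-O-acetyl trimer F3. The methanolysis of step 20 removes the extra acetate with the others and gives 25.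

**Step 9.** Two processes are of concern: bromonium formation on the aryl face, which would give the separable 2,3-trans diastereomer, and base-induced collapse of the bromohydrin to a labile 3,4-epoxide before carboxylation. The fallback sets out from 12 and returns at 14. NBS (1 equiv, MeCN, 0 °C) brominates C6 to give the bromochromene F4. Woodward cis-hydroxylation (iodine and AgOAc in moist acetic acid) then puts both oxygens on the aryl face through an acetoxonium ion without any alkoxide, giving the hydroxy acetate F5. K2CO3 in MeOH removes the acetate and the pivalate to give the phenolic diol F6, and t-BuCOCl with Et3N at 0 °C re-acylates only the phenol to give the diol F7. 1,1'-Carbonyldiimidazole closes the carbonate 14.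

**Step 17.** Catalyst control may be eroded if hydrogen bonding of the dioxirane to the allylic hydroxyl steers oxygen to the threo face, and the carbinol may be over-oxidised. The fallback sets out from 21 and returns at 22 without a new compound. It is the hydroxyl-directed Sharpless epoxidation (Ti(OiPr)4, L-(+)-diisopropyl tartrate, t-BuOOH, 4 Å molecular sieves, CH2Cl2, −20 °C), for which the (R)-carbinol is the fast-reacting, erythro-selective partner of the L-tartrate. It must be run with short contact time and a non-acidic quench, because the tetravalent titanium alkoxide can open the product.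

**Step 18 (and its twin, step 12).** Inversion may be incomplete through ionisation at the benzylic carbinol, or coupling with the ortho-substituted phenol may be slow so that the activated alcohol is diverted. The fallback sets out from 22 and returns at 23. MsCl and Et3N at −30 °C give the mesylate F8, and the caesium salt of 10 (Cs2CO3, DMF, 0 °C) displaces it by SN2 with the same inversion.

**Step 21.** The benzylic C4–OH of unit B, activated by the para oxygen, may be lost by hydrogenolysis in competition with ether cleavage. The fallback sets out from 25 and returns at 26 without a new compound. It is single-electron debenzylation with lithium naphthalenide (LiC10H8, THF, −40 °C, then degassed aq. NH4Cl), in which the C4 oxygen is a lithium alkoxide and not a leaving group.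

## Further compounds

F1 | step 19 | hydroxy acetate from 23 (C4 acetate anti to the C3 hydroxyl) | CC(C)(C)C(=O)Oc1ccc(cc1)[C@@H](Oc1cccc(OCc2ccccc2)c1OCc1ccccc1)[C@H](O)[C@H](OC(C)=O)c1cc2c(c(OCc3ccccc3)c1OCc1ccccc1)O[C@H](c1ccc(OC(=O)C(C)(C)C)cc1)[C@@H](OC(C)=O)[C@@H]2c1cc2c(c(OCc3ccccc3)c1OCc1ccccc1)O[C@H](c1ccc(OC(=O)C(C)(C)C)cc1)[C@@H]1OC(=O)O[C@H]21
F2 | step 19 | C3,C4-diacetate from F1 | CC(C)(C)C(=O)Oc1ccc(cc1)[C@@H](Oc1cccc(OCc2ccccc2)c1OCc1ccccc1)[C@H](OC(C)=O)[C@H](OC(C)=O)c1cc2c(c(OCc3ccccc3)c1OCc1ccccc1)O[C@H](c1ccc(OC(=O)C(C)(C)C)cc1)[C@@H](OC(C)=O)[C@@H]2c1cc2c(c(OCc3ccccc3)c1OCc1ccccc1)O[C@H](c1ccc(OC(=O)C(C)(C)C)cc1)[C@@H]1OC(=O)O[C@H]21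
F3 | step 19 | 3-O-acetate of 24 on unit T | CC(C)(C)C(=O)Oc1ccc(cc1)[C@H]1Oc2c(ccc(OCc3ccccc3)c2OCc2ccccc2)[C@H](c2cc3c(c(OCc4ccccc4)c2OCc2ccccc2)O[C@H](c2ccc(OC(=O)C(C)(C)C)cc2)[C@@H](OC(C)=O)[C@@H]3c2cc3c(c(OCc4ccccc4)c2OCc2ccccc2)O[C@H](c2ccc(OC(=O)C(C)(C)C)cc2)[C@@H]2OC(=O)O[C@H]32)[C@H]1OC(C)=O
F4 | step 9 | (2S)-7,8-bis(benzyloxy)-6-bromo-2-[4-(pivaloyloxy)phenyl]-2H-chromene | CC(C)(C)C(=O)Oc1ccc(cc1)[C@H]1Oc2c(C=C1)cc(Br)c(OCc3ccccc3)c2OCc1ccccc1
F5 | step 9 | all-cis 3-acetoxy-7,8-bis(benzyloxy)-6-bromo-2-[4-(pivaloyloxy)phenyl]chroman-4-ol | Brc1cc2c(c(OCc3ccccc3)c1OCc1ccccc1)O[C@H](c1ccc(OC(=O)C(C)(C)C)cc1)[C@H](OC(C)=O)[C@@H]2O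
F6 | step 9 | all-cis 7,8-bis(benzyloxy)-6-bromo-2-(4-hydroxyphenyl)chromane-3,4-diol | Brc1cc2c(c(OCc3ccccc3)c1OCc1ccccc1)O[C@H](c1ccc(O)cc1)[C@H](O)[C@@H]2O
F7 | step 9 | all-cis 7,8-bis(benzyloxy)-6-bromo-2-[4-(pivaloyloxy)phenyl]chromane-3,4-diol | Brc1cc2c(c(OCc3ccccc3)c1OCc1ccccc1)O[C@H](c1ccc(OC(=O)C(C)(C)C)cc1)[C@H](O)[C@@H]2O
F0 | step 17 | none | none
F8 | step 18 | methanesulfonate of 22 | CC(C)(C)C(=O)Oc1ccc(cc1)[C@H](OS(C)(=O)=O)[C@@H]1O[C@H]1c1cc2c(c(OCc3ccccc3)c1OCc1ccccc1)O[C@H](c1ccc(OC(=O)C(C)(C)C)cc1)[C@@H](OC(C)=O)[C@@H]2c1cc2c(c(OCc3ccccc3)c1OCc1ccccc1)O[C@H](c1ccc(OC(=O)C(C)(C)C)cc1)[C@@H]1OC(=O)O[C@H]21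
F0 | step 21 | none | none
A1 | alternative 1 | unit T carrying on C4 the new ring A of M (free C8a hydroxyl, tert-butoxy on C8 and C7) | c5ccccc5COc1ccc([C@H]2Oc3c(ccc(OCc5ccccc5)c3OCc5ccccc5)[C@H](c3ccc(O)c(OC(C)(C)C)c3OC(C)(C)C)[C@H]2OCc5ccccc5)cc1
A2 | alternative 1 | diazo enone on C4 of unit T | c5ccccc5COc1ccc([C@H]2Oc3c(ccc(OCc5ccccc5)c3OCc5ccccc5)[C@H](C(=[N+]=[N-])C(=O)C=C)[C@H]2OCc5ccccc5)cc1
A3 | alternative 1 | di-tert-butoxyethyne | CC(C)(C)OC#COC(C)(C)C
A4 | alternative 2 | benzyl-protected trimer with free 3,4-cis diol on B | c5ccccc5COc1ccc([C@H]2Oc3c(ccc(OCc5ccccc5)c3OCc5ccccc5)[C@H](c3cc4c(c(OCc5ccccc5)c3OCc5ccccc5)O[C@H](c3ccc(OCc5ccccc5)cc3)[C@@H](OCc5ccccc5)[C@@H]4c3cc4c(c(OCc5ccccc5)c3OCc5ccccc5)O[C@H](c3ccc(OCc5ccccc5)cc3)[C@H](O)[C@@H]4O)[C@H]2OCc5ccccc5)cc1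
A5 | alternative 2 | dialdehyde precursor (aryl aldehyde on C4a of B, α-aryloxy aldehyde at the future C3) | c5ccccc5COc1ccc([C@H]2Oc3c(ccc(OCc5ccccc5)c3OCc5ccccc5)[C@H](c3cc4c(c(OCc5ccccc5)c3OCc5ccccc5)O[C@H](c3ccc(OCc5ccccc5)cc3)[C@@H](OCc5ccccc5)[C@@H]4c3cc(C=O)c(c(OCc5ccccc5)c3OCc5ccccc5)O[C@H](c3ccc(OCc5ccccc5)cc3)C=O)[C@H]2OCc5ccccc5)cc1
A6 | alternative 3 | protected trimer with a pinacol boronate on C3 of M | c5ccccc5COc1ccc([C@H]2Oc3c(ccc(OCc5ccccc5)c3OCc5ccccc5)[C@H](c3cc4c(c(OCc5ccccc5)c3OCc5ccccc5)O[C@H](c3ccc(OCc5ccccc5)cc3)[C@@H](B6OC(C)(C)C(C)(C)O6)[C@@H]4c3cc4c(c(OCc5ccccc5)c3OCc5ccccc5)O[C@H](c3ccc(OCc5ccccc5)cc3)[C@H](OC6(C)C)[C@@H]4O6)[C@H]2OCc5ccccc5)cc1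
A7 | alternative 3 | diaryl carbinol (ring A of M with free C8a hydroxyl, carbinol carbon bonded to C4a of M and C6 of B, configuration at the carbinol immaterial) | c7ccccc7COc1ccc([C@H]2Oc3c(ccc(OCc7ccccc7)c3OCc7ccccc7)[C@H](c3cc(C(O)c4cc5c(c(OCc7ccccc7)c4OCc7ccccc7)O[C@H](c4ccc(OCc7ccccc7)cc4)[C@H](OC6(C)C)[C@@H]5O6)c(O)c(OCc7ccccc7)c3OCc7ccccc7)[C@H]2OCc7ccccc7)cc1
A8 | alternative 3 | (E)-2-[2-(4-benzyloxyphenyl)ethenyl]-4,4,5,5-tetramethyl-1,3,2-dioxaborolane | c1ccccc1COc1ccc(/C=C/B2OC(C)(C)C(C)(C)O2)cc1
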